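**Retrosynthetic overview**

1. Target 26 ⇐ hydroxy sulfone 25 ⇐ macrocyclic sulfone ester 24, by removal of a phenylsulfonyl group from C10 and reduction of a C4 ester.
2. 24 ⇐ open-chain bromo sulfone 22. The only ring, the 14-membered carbocycle, is closed at C9–C10. This bond is the central sp3–sp3 bond of the ring 1,5-diene C7=C8–C9–C10–C11=C12. Both carbons are allylic CH2 termini and natively electrophilic, so a sulfonyl group on C10 reverses its polarity and lets it displace an allylic bromide on C9.
3. 22 ⇐ aldehyde 13 (C10–C14, C1–C3, side chain) + phosphonate 19 (C4–C9), joined by a Z-selective olefination that sets C3=C4.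
4. 13 ⇐ allylic alcohol 10 by a Johnson–Claisen rearrangement that sets C1 and the E C15=C16 olefin ⇐ enal 7 ⇐ nerol 1, which supplies the Z C11=C12 olefin.
5. Ring order: one ring only, formed in step 17.

Key step: step 17

Remark (numbering used throughout): ring C1 (stereocentre)–C2H2–C3H=C4(CH2OH)–C5H2–C6H2–C7H=C8(CH3)–C9H2–C10H2–C11H=C12(CH3)–C13H2–C14H2–back to C1; side chain on C1: C15(CH3)=C16H–C17H2–C18H=C19(CH3)2. The target is 1R, with ring-trans C3=C4 (CIP Z), 7E, 11Z and 15E.

Remark (assumption): the (R)-configured phosphoric acid of step 6 is taken to deliver the allyl group to the re face of the enal, as it does with aryl and alkenyl aldehydes; this gives the (R)-carbinol that step 8 needs.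

**Route**

Step 1
Reactants: 1 nerol
Product: 2 neryl bromide
Conditions: CBr4, PPh3, CH2Cl2, −20 → 0 °C
Reagents that add atoms: carbon tetrabromide, BrC(Br)(Br)Br
Why: Appel bromination: SN2 displacement at the primary allylic carbon at low temperature keeps the Z olefin; no stereocentre is formed.

Step 2
Reactants: 2 neryl bromide
Product: 3 neryl phenyl sulfone
Conditions: PhSO2Na, DMF, 0 °C → rt
Reagents that add atoms: sodium benzenesulfinate, [Na+].[O-]S(=O)c1ccccc1
Why: SN2 S-alkylation of the ambident sulfinate by the allylic bromide in a dipolar aprotic solvent should give the sulfone with the Z olefin intact; no stereocentre is formed.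

Step 3
Reactants: 3 neryl phenyl sulfone
Product: 4 6,7-epoxyneryl phenyl sulfone (racemic)
Conditions: mCPBA (1.05 equiv), NaHCO3, CH2Cl2, 0 °C
Reagents that add atoms: 3-chloroperoxybenzoic acid, OOC(=O)c1cccc(Cl)c1
Why: Prilezhaev epoxidation: the electron-rich distal trisubstituted olefin should react far faster than the olefin deactivated by the allylic sulfonyl group; the epoxide stereocentre is racemic and is destroyed in step 4.

Step 4
Reactants: 4 6,7-epoxyneryl phenyl sulfone
Product: 6 (4Z)-4-methyl-6-(phenylsulfonyl)hex-4-enal, via diol 5 (not isolated)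
Conditions: H5IO6 (1.2 equiv), THF/H2O, 0 °C → rt
Reagents that add atoms: none
Why: Acid-promoted epoxide hydrolysis (water enters at the tertiary carbon) followed by Malaprade glycol cleavage with the same reagent should give the aldehyde, whose oxygen is the former epoxide oxygen.

Step 5
Reactants: 6 (4Z)-4-methyl-6-(phenylsulfonyl)hex-4-enal
Product: 7 (2E,6Z)-2,6-dimethyl-8-(phenylsulfonyl)octa-2,6-dienal
Conditions: Ph3P=C(CH3)CHO (1.2 equiv), toluene, 90 °C
Reagents that add atoms: 2-(triphenylphosphoranylidene)propanal, CC(C=O)=P(c1ccccc1)(c1ccccc1)c1ccccc1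
Why: Wittig olefination with a stabilised formyl ylide should give the (E)-2-methyl enal under thermodynamic control, and the ylide should not react further with the less electrophilic enal product.

Step 6
Reactants: 7 (2E,6Z)-2,6-dimethyl-8-(phenylsulfonyl)octa-2,6-dienal
Product: 9 (4R,5E,9Z)-5,9-dimethyl-11-(phenylsulfonyl)undeca-1,5,9-trien-4-ol, via pinacol borate 8 (not isolated)
Conditions: allylB(pin) (1.3 equiv), (R)-3,3′-bis(2,4,6-triisopropylphenyl)-1,1′-binaphthyl-2,2′-diyl hydrogen phosphate (5 mol %), toluene, −30 °C; aq. NaHCO3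
Reagents that add atoms: allylboronic acid pinacol ester, C=CCB1OC(C)(C)C(C)(C)O1
Why: Chiral phosphoric acid-catalysed allylboration through a closed chair transition state: the acid binds a boronate oxygen and the formyl hydrogen and is expected to expose the re face of the aldehyde, which sets the (R)-carbinol at C16.

Step 7
Reactants: 9 (4R,5E,9Z)-5,9-dimethyl-11-(phenylsulfonyl)undeca-1,5,9-trien-4-ol
Product: 10 (5R,6E,10Z)-2,6,10-trimethyl-12-(phenylsulfonyl)dodeca-2,6,10-trien-5-ol
Conditions: 2-methyl-2-butene (excess), second-generation Grubbs catalyst RuCl2(=CHPh)(PCy3)(H2IMes) (3 mol %), CH2Cl2, 35 °C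
Reagents that add atoms: 2-methyl-2-butene, CC=C(C)C
Why: Olefin cross-metathesis: only the monosubstituted vinyl group should load the ruthenium carbene and be capped as a prenyl group, while the trisubstituted olefins, the alcohol and the sulfone stay inert; the C16 stereocentre is untouched.

Step 8
Reactants: 10 (5R,6E,10Z)-2,6,10-trimethyl-12-(phenylsulfonyl)dodeca-2,6,10-trien-5-ol
Product: 12 ethyl (3R,4E)-4,8-dimethyl-3-[(3Z)-3-methyl-5-(phenylsulfonyl)pent-3-en-1-yl]nona-4,7-dienoate, via ketene acetal 11 (not isolated)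
Conditions: CH3C(OEt)3 (6 equiv), EtCO2H (0.1 equiv), BHT (trace), xylene, 135 °C, EtOH distilled off
Reagents that add atoms: triethyl orthoacetate, CC(OCC)(OCC)OCC
Why: Johnson–Claisen rearrangement of ketene acetal 11 through a chair transition state with the C17 chain equatorial should give the E C15=C16 olefin and transfer the C16 configuration suprafacially across the (E)-C15=C1 olefin to the new C1–C2 bond, which sets (R)-C1.

Step 9
Reactants: 12 ethyl (3R,4E)-4,8-dimethyl-3-[(3Z)-3-methyl-5-(phenylsulfonyl)pent-3-en-1-yl]nona-4,7-dienoate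
Product: 13 (3R,4E)-4,8-dimethyl-3-[(3Z)-3-methyl-5-(phenylsulfonyl)pent-3-en-1-yl]nona-4,7-dienal
Conditions: i-Bu2AlH (1.1 equiv), CH2Cl2, −78 °C; MeOH, aq. sodium potassium tartrate
Reagents that add atoms: none
Why: Low-temperature half-reduction of the ester with one equivalent of i-Bu2AlH should stop at the aldehyde; sulfone and olefins are inert, and C1, β to the carbonyl, cannot epimerise.

Step 10
Reactants: 14 5-bromo-2-methylpent-2-ene
Product: 15 (2E)-5-bromo-2-methylpent-2-en-1-ol
Conditions: SeO2 (0.3 equiv), t-BuOOH (3 equiv), salicylic acid (0.1 equiv), CH2Cl2, rt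
Reagents that add atoms: tert-butyl hydroperoxide, CC(C)(C)OO (oxygen relayed through selenium dioxide, O=[Se]=O)
Why: Riley allylic oxidation (ene reaction then [2,3]-sigmatropic shift) should attack the methyl group trans to the chain of the trisubstituted olefin, which fixes the E C7=C8 geometry of the future ring.

Step 11
Reactants: 15 (2E)-5-bromo-2-methylpent-2-en-1-ol
Product: 16 {[(2E)-5-bromo-2-methylpent-2-en-1-yl]oxy}(tert-butyl)dimethylsilane
Conditions: TBSCl, imidazole, CH2Cl2, 0 °C → rt
Reagents that add atoms: tert-butyldimethylsilyl chloride, CC(C)(C)[Si](C)(C)Cl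
Why: Standard silylation of the primary allylic alcohol masks the C9 oxygen through the anionic steps.

Step 12
Reactants: 16 {[(2E)-5-bromo-2-methylpent-2-en-1-yl]oxy}(tert-butyl)dimethylsilane
Product: 17 tert-butyl{[(2E)-5-iodo-2-methylpent-2-en-1-yl]oxy}dimethylsilane
Conditions: NaI (3 equiv), acetone, reflux
Reagents that add atoms: sodium iodide, [Na+].[I-]
Why: Finkelstein exchange (SN2) should give the more reactive primary iodide; the allylic silyl ether is inert.

Step 13
Reactants: 17 tert-butyl{[(2E)-5-iodo-2-methylpent-2-en-1-yl]oxy}dimethylsilane; 18 methyl bis(2,2,2-trifluoroethyl)phosphonoacetate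
Product: 19 methyl (5E)-2-[bis(2,2,2-trifluoroethoxy)phosphoryl]-7-[(tert-butyldimethylsilyl)oxy]-6-methylhept-5-enoate (racemic at C2)
Conditions: 18 (1.5 equiv), NaH (1.4 equiv), DMSO, rt; then 17, rt → 40 °C
Reagents that add atoms: none
Why: C-Alkylation of the stabilised phosphonoacetate anion by the primary iodide (SN2) installs the C5–C9 chain on C4; the new centre is racemic and becomes sp2 in step 14.

Step 14
Reactants: 13 (3R,4E)-4,8-dimethyl-3-[(3Z)-3-methyl-5-(phenylsulfonyl)pent-3-en-1-yl]nona-4,7-dienal; 19 methyl (5E)-2-[bis(2,2,2-trifluoroethoxy)phosphoryl]-7-[(tert-butyldimethylsilyl)oxy]-6-methylhept-5-enoate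
Product: 20 methyl (2Z,5R,6E)-2-{(3E)-5-[(tert-butyldimethylsilyl)oxy]-4-methylpent-3-en-1-yl}-6,10-dimethyl-5-[(3Z)-3-methyl-5-(phenylsulfonyl)pent-3-en-1-yl]undeca-2,6,9-trienoate
Conditions: 19 (1.2 equiv), KN(SiMe3)2 (1.15 equiv), 18-crown-6 (3 equiv), THF, −78 °C; then 13, −78 °C
Reagents that add atoms: none
Why: Still–Gennari olefination: the electron-poor bis(trifluoroethyl) phosphonate with a dissociated potassium counter-ion eliminates fast under kinetic control, which should give the (Z)-enoate with the ester cis to C2; the base is consumed by the phosphonate before the aldehyde and the sulfone meet it.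

Step 15
Reactants: 20 silyl ether enoate
Product: 21 methyl (2Z,5R,6E)-2-[(3E)-5-hydroxy-4-methylpent-3-en-1-yl]-6,10-dimethyl-5-[(3Z)-3-methyl-5-(phenylsulfonyl)pent-3-en-1-yl]undeca-2,6,9-trienoate
Conditions: HF·pyridine, pyridine, THF, 0 °C → rt
Reagents that add atoms: none
Why: Fluoride-mediated cleavage of the silyl ether frees the C9 allylic alcohol under buffered conditions that leave the enoate and the sulfone alone.

Step 16
Reactants: 21 C9 allylic alcohol
Product: 22 methyl (2Z,5R,6E)-2-[(3E)-5-bromo-4-methylpent-3-en-1-yl]-6,10-dimethyl-5-[(3Z)-3-methyl-5-(phenylsulfonyl)pent-3-en-1-yl]undeca-2,6,9-trienoate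
Conditions: CBr4, PPh3, CH2Cl2, −20 °C
Reagents that add atoms: carbon tetrabromide, BrC(Br)(Br)Br
Why: Appel bromination (SN2 at the primary allylic carbon) should give the C9 bromide without allylic transposition; the product is used at once.

Step 17
Reactants: 22 open-chain bromo sulfone ester
Product: 24 methyl (1Z,4R,7Z,11E)-7,11-dimethyl-4-[(2E)-6-methylhepta-2,5-dien-2-yl]-9-(phenylsulfonyl)cyclotetradeca-1,7,11-triene-1-carboxylate (both epimers at the sulfonyl carbon, C10 of the target numbering), via lithiated sulfone 23 (not isolated)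
Conditions: LiN(SiMe3)2 (1.05 equiv) added over 4 h to 22 (0.002 M in THF), −78 °C, then → −20 °C; aq. NH4Cl
Reagents that add atoms: none
Why: LiN(SiMe3)2 removes a C10 proton (the most acidic site, flanked by the sulfonyl group and the C11=C12 olefin) to give lithiated allyl sulfone 23, whose α-carbon displaces the primary allylic bromide at C9 in an intramolecular SN2 reaction, so two carbons that are both natively electrophilic allylic termini are joined through sulfone-mediated polarity reversal. The closest known reaction type is the alkylation of prenyl-type sulfone carbanions by (E)-2-methylalk-2-enyl bromides used for head-to-tail terpenoid coupling, including its intramolecular high-dilution form for 14-membered cembranoid rings. The single ring formed is the 14-membered carbocycle, closed in the 14-exo-tet mode with bromide leaving outside the ring. The only new stereocentre is the sulfonyl-bearing C10, which is not controlled and need not be, because both epimers converge when the sulfonyl group is removed in step 19; C1 is remote and untouched. The step needs α- over γ-attack of the allyl anion and SN2 over SN2′ at the bromide (secured by the fully substituted γ-carbon C12 and the unhindered primary C9), retention of the Z C11=C12 and E C7=C8 geometries (secured by the configurational stability of the α-sulfonyl allyllithium at −78 °C and by direct displacement without an allyl cation or allyl-metal species), and ring closure over oligomerisation (secured by 0.002 M dilution). Adding the base to the substrate keeps the amide from ever being in excess, so the less acidic γ-protons of the (Z)-enoate should be left alone.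

Step 18
Reactants: 24 macrocyclic sulfone ester
Product: 25 {(1Z,4R,7Z,11E)-7,11-dimethyl-4-[(2E)-6-methylhepta-2,5-dien-2-yl]-9-(phenylsulfonyl)cyclotetradeca-1,7,11-trien-1-yl}methanol (both sulfonyl epimers)
Conditions: i-Bu2AlH (3 equiv), CH2Cl2, −78 °C; aq. sodium potassium tartrate
Reagents that add atoms: none
Why: 1,2-Reduction of the conjugated ester by i-Bu2AlH at −78 °C should give the C4 hydroxymethyl group; the sulfone and the olefins are inert.

Step 19
Reactants: 25 macrocyclic hydroxy sulfone
Product: 26 target, [(1Z,4R,7Z,11E)-7,11-dimethyl-4-[(2E)-6-methylhepta-2,5-dien-2-yl]cyclotetradeca-1,7,11-trien-1-yl]methanol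
Conditions: PdCl2(dppp) (10 mol %), LiBHEt3 (4 equiv), THF, 0 °C → rt
Reagents that add atoms: none
Why: Palladium-catalysed hydride substitution of the allylic sulfone: zerovalent palladium formed in situ ionises the C10–S bond and hydride is delivered to the less substituted allyl terminus C10, so C11=C12 should keep its position and Z geometry and both C10 epimers converge on the target.

**Compound list**

1 | nerol, (2Z)-3,7-dimethylocta-2,6-dien-1-ol | CC(C)=CCC/C(C)=C\CO | starting material
2 | neryl bromide, (2Z)-1-bromo-3,7-dimethylocta-2,6-diene | CC(C)=CCC/C(C)=C\CBr | intermediate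
3 | neryl phenyl sulfone, {[(2Z)-3,7-dimethylocta-2,6-dien-1-yl]sulfonyl}benzene | CC(C)=CCC/C(C)=C\CS(=O)(=O)c1ccccc1 | intermediate
4 | 6,7-epoxyneryl phenyl sulfone (racemic), 2,2-dimethyl-3-[(3Z)-3-methyl-5-(phenylsulfonyl)pent-3-en-1-yl]oxirane | CC1(C)OC1CC/C(C)=C\CS(=O)(=O)c1ccccc1 | intermediate
5 | (6Z)-2,6-dimethyl-8-(phenylsulfonyl)oct-6-ene-2,3-diol (racemic, not isolated) | CC(C)(O)C(O)CC/C(C)=C\CS(=O)(=O)c1ccccc1 | intermediate
6 | (4Z)-4-methyl-6-(phenylsulfonyl)hex-4-enal | O=CCC/C(C)=C\CS(=O)(=O)c1ccccc1 | intermediate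
7 | (2E,6Z)-2,6-dimethyl-8-(phenylsulfonyl)octa-2,6-dienal | O=C/C(C)=C/CC/C(C)=C\CS(=O)(=O)c1ccccc1 | intermediate
8 | pinacol borate of 9 (not isolated) | C=CC[C@@H](OB1OC(C)(C)C(C)(C)O1)/C(C)=C/CC/C(C)=C\CS(=O)(=O)c1ccccc1 | intermediate
9 | (4R,5E,9Z)-5,9-dimethyl-11-(phenylsulfonyl)undeca-1,5,9-trien-4-ol | C=CC[C@@H](O)/C(C)=C/CC/C(C)=C\CS(=O)(=O)c1ccccc1 | intermediate
10 | (5R,6E,10Z)-2,6,10-trimethyl-12-(phenylsulfonyl)dodeca-2,6,10-trien-5-ol | CC(C)=CC[C@@H](O)/C(C)=C/CC/C(C)=C\CS(=O)(=O)c1ccccc1 | intermediate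
11 | 1-ethoxyvinyl ether (mixed ketene acetal) of 10 (not isolated) | C=C(OCC)O[C@H](CC=C(C)C)/C(C)=C/CC/C(C)=C\CS(=O)(=O)c1ccccc1 | intermediate
12 | ethyl (3R,4E)-4,8-dimethyl-3-[(3Z)-3-methyl-5-(phenylsulfonyl)pent-3-en-1-yl]nona-4,7-dienoate | CCOC(=O)C[C@@H](CC/C(C)=C\CS(=O)(=O)c1ccccc1)/C(C)=C/CC=C(C)C | intermediate
13 | (3R,4E)-4,8-dimethyl-3-[(3Z)-3-methyl-5-(phenylsulfonyl)pent-3-en-1-yl]nona-4,7-dienal | O=CC[C@@H](CC/C(C)=C\CS(=O)(=O)c1ccccc1)/C(C)=C/CC=C(C)C | intermediate
14 | 5-bromo-2-methylpent-2-ene | CC(C)=CCCBr | starting material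
15 | (2E)-5-bromo-2-methylpent-2-en-1-ol | OC/C(C)=C/CCBr | intermediate
16 | {[(2E)-5-bromo-2-methylpent-2-en-1-yl]oxy}(tert-butyl)dimethylsilane | CC(C)(C)[Si](C)(C)OC/C(C)=C/CCBr | intermediate
17 | tert-butyl{[(2E)-5-iodo-2-methylpent-2-en-1-yl]oxy}dimethylsilane | CC(C)(C)[Si](C)(C)OC/C(C)=C/CCI | intermediate
18 | methyl bis(2,2,2-trifluoroethyl)phosphonoacetate | COC(=O)CP(=O)(OCC(F)(F)F)OCC(F)(F)F | starting material
19 | methyl (5E)-2-[bis(2,2,2-trifluoroethoxy)phosphoryl]-7-[(tert-butyldimethylsilyl)oxy]-6-methylhept-5-enoate (racemic) | COC(=O)C(CC/C=C(\C)CO[Si](C)(C)C(C)(C)C)P(=O)(OCC(F)(F)F)OCC(F)(F)F | intermediate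
20 | methyl (2Z,5R,6E)-2-{(3E)-5-[(tert-butyldimethylsilyl)oxy]-4-methylpent-3-en-1-yl}-6,10-dimethyl-5-[(3Z)-3-methyl-5-(phenylsulfonyl)pent-3-en-1-yl]undeca-2,6,9-trienoate | COC(=O)/C(CC/C=C(\C)CO[Si](C)(C)C(C)(C)C)=C\C[C@@H](CC/C(C)=C\CS(=O)(=O)c1ccccc1)/C(C)=C/CC=C(C)C | intermediate
21 | methyl (2Z,5R,6E)-2-[(3E)-5-hydroxy-4-methylpent-3-en-1-yl]-6,10-dimethyl-5-[(3Z)-3-methyl-5-(phenylsulfonyl)pent-3-en-1-yl]undeca-2,6,9-trienoate | COC(=O)/C(CC/C=C(\C)CO)=C\C[C@@H](CC/C(C)=C\CS(=O)(=O)c1ccccc1)/C(C)=C/CC=C(C)C | intermediate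
22 | methyl (2Z,5R,6E)-2-[(3E)-5-bromo-4-methylpent-3-en-1-yl]-6,10-dimethyl-5-[(3Z)-3-methyl-5-(phenylsulfonyl)pent-3-en-1-yl]undeca-2,6,9-trienoate | COC(=O)/C(CC/C=C(\C)CBr)=C\C[C@@H](CC/C(C)=C\CS(=O)(=O)c1ccccc1)/C(C)=C/CC=C(C)C | intermediate
23 | lithiated sulfone of 22, carbanion at C10 (not isolated) | [Li+].COC(=O)/C(CC/C=C(\C)CBr)=C\C[C@@H](CC/C(C)=C\[CH-]S(=O)(=O)c1ccccc1)/C(C)=C/CC=C(C)C | intermediate
24 | methyl (1Z,4R,7Z,11E)-7,11-dimethyl-4-[(2E)-6-methylhepta-2,5-dien-2-yl]-9-(phenylsulfonyl)cyclotetradeca-1,7,11-triene-1-carboxylate (both sulfonyl epimers) | COC(=O)/C1=C\C[C@H](/C(C)=C/CC=C(C)C)CC/C(C)=C\C(S(=O)(=O)c2ccccc2)C/C(C)=C/CC1 | intermediate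
25 | {(1Z,4R,7Z,11E)-7,11-dimethyl-4-[(2E)-6-methylhepta-2,5-dien-2-yl]-9-(phenylsulfonyl)cyclotetradeca-1,7,11-trien-1-yl}methanol (both sulfonyl epimers) | OC/C1=C\C[C@H](/C(C)=C/CC=C(C)C)CC/C(C)=C\C(S(=O)(=O)c2ccccc2)C/C(C)=C/CC1 | intermediate
26 | CNP0288338.1, [(1Z,4R,7Z,11E)-7,11-dimethyl-4-[(2E)-6-methylhepta-2,5-dien-2-yl]cyclotetradeca-1,7,11-trien-1-yl]methanol | CC(C)=CC/C=C(\C)[C@H]1C/C=C(\CO)CC/C=C(\C)CC/C=C(/C)CC1 | target

**Step count and risks**

Total steps: 19. Longest linear sequence: 15 (steps 1–9 and 14–19, from nerol); steps 10–13 build the phosphonate fragment.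

Step 17 (ring closure). What may go wrong: intermolecular alkylation may outrun ring closure and give oligomers; the amide base may abstract a γ-proton of the (Z)-enoate; the carbanion may add to the ester or the enoate. Fallback: cyclise at the alcohol oxidation level with the C4 substituent masked, so that the substrate can be fed slowly into excess base. The fallback sets out from 20. i-Bu2AlH (CH2Cl2, −78 °C) should give the C4 allylic alcohol F1. TBDPSCl and imidazole should give the bis-silyl ether F2. PPTS in MeOH should remove only the primary TBS ether and give the C9 alcohol F3. CBr4 and PPh3 should give the C9 bromide F4. F4, which no longer carries a base-sensitive group, is added by syringe pump to KN(SiMe3)2 (1.5 equiv) and 18-crown-6 in THF (final 0.002 M, −40 °C), which should give the macrocyclic sulfone silyl ether F5. Bu4NF in THF should then give 25, where the fallback rejoins the route.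

Step 6 (allylboration). What may go wrong: facial discrimination in the allyl transfer to the α-branched enal may be poor, which would lower the enantiomeric purity at C16 and, after step 8, at C1. Fallback: set the carbinol by asymmetric reduction instead of asymmetric allylation. The fallback sets out from 10 of inadequate enantiomeric purity. Dess–Martin periodinane (NaHCO3, CH2Cl2) should give the ketone F6. Reduction with BH3·SMe2 and (S)-tetrahydro-1-methyl-3,3-diphenyl-1H,3H-pyrrolo[1,2-c][1,3,2]oxazaborole (10 mol %, THF, −30 °C; CBS reduction, with the α-branched alkenyl group as the large substituent) should return (R)-10, where the fallback rejoins the route.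

Step 19 (desulfonylation). What may go wrong: hydride may be delivered to C12 instead of C10, which would shift the olefin to C10=C11; syn/anti equilibration of the allylpalladium species in the constrained ring may erode the Z geometry of C11=C12. Fallback: electron-transfer cleavage instead of palladium hydride chemistry. The fallback sets out from 25 and goes directly to 26 with lithium in ethylamine/THF at −78 °C, the hydroxyl being carried as its lithium alkoxide. This cleaves the C–S bond without any allylpalladium species and makes no new compound (F0).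

Further compounds
F1 | step 17 | (2Z,5R,6E)-2-{(3E)-5-[(tert-butyldimethylsilyl)oxy]-4-methylpent-3-en-1-yl}-6,10-dimethyl-5-[(3Z)-3-methyl-5-(phenylsulfonyl)pent-3-en-1-yl]undeca-2,6,9-trien-1-ol | OC/C(CC/C=C(\C)CO[Si](C)(C)C(C)(C)C)=C\C[C@@H](CC/C(C)=C\CS(=O)(=O)c1ccccc1)/C(C)=C/CC=C(C)C
F2 | step 17 | tert-butyldiphenylsilyl ether of F1 (C4 CH2OTBDPS, C9 OTBS) | CC(C)(C)[Si](c1ccccc1)(c1ccccc1)OC/C(CC/C=C(\C)CO[Si](C)(C)C(C)(C)C)=C\C[C@@H](CC/C(C)=C\CS(=O)(=O)c1ccccc1)/C(C)=C/CC=C(C)C
F3 | step 17 | C9 alcohol with C4 CH2OTBDPS | CC(C)(C)[Si](c1ccccc1)(c1ccccc1)OC/C(CC/C=C(\C)CO)=C\C[C@@H](CC/C(C)=C\CS(=O)(=O)c1ccccc1)/C(C)=C/CC=C(C)C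
F4 | step 17 | C9 bromide with C4 CH2OTBDPS | CC(C)(C)[Si](c1ccccc1)(c1ccccc1)OC/C(CC/C=C(\C)CBr)=C\C[C@@H](CC/C(C)=C\CS(=O)(=O)c1ccccc1)/C(C)=C/CC=C(C)C
F5 | step 17 | tert-butyldiphenylsilyl ether of 25 (macrocyclic sulfone, both sulfonyl epimers) | CC(C)(C)[Si](c1ccccc1)(c1ccccc1)OC/C1=C\C[C@H](/C(C)=C/CC=C(C)C)CC/C(C)=C\C(S(=O)(=O)c2ccccc2)C/C(C)=C/CC1
F6 | step 6 | (6E,10Z)-2,6,10-trimethyl-12-(phenylsulfonyl)dodeca-2,6,10-trien-5-one | CC(C)=CCC(=O)/C(C)=C/CC/C(C)=C\CS(=O)(=O)c1ccccc1
F0 | step 19 | none | none
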